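## Retrosynthetic overview (C1–C7 = heptanoid chain, C1 carries the guaiacyl ring)
1. Rhoiptelol B ⇐ 2,6-cis-tetrahydropyran-4-one. The axial C3-OH is set last by equatorial hydride delivery, and all silyl groups come off in the same flask.
2. The only ring is built in one operation from a terminal epoxide, CO and a vinylarene. A C4 radical takes up CO to give the C3 acyl radical, which adds to the styrene CH2 (C4–C3 and C3–C2 bonds).
3. Loss of β-H gives the β-hydroxy enone, which closes O–C1 by a reversible 6-endo oxa-Michael addition. This sets the 2,6-cis relationship.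
4. Epoxide ⇐ (S,S)-diepoxybutane, which supplies C4–C7 and both the C5 and C6 stereocentres, opened once by a 4-oxidophenyl Grignard reagent.
5. Vinylarene ⇐ catechol by O-methylation, para-bromination, vinylation and silylation.

Assumption: (2S,3S)-1,2:3,4-diepoxybutane is bought as the single enantiomer from speciality suppliers. Otherwise it is one KOH step from commercial L-threitol 1,4-dimesylate.

## Route

Step 1
Reactants: 1 catechol
Product: 2 guaiacol (2-methoxyphenol)
Conditions: MeI (1.0 equiv), K2CO3 (1.0 equiv), acetone, reflux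
Reagents that add atoms: iodomethane, CI
Why: Williamson O-alkylation with one equivalent each of base and MeI stops mainly at the mono-ether, and catechol and veratrole are removed by base extraction and distillation.

Step 2
Reactants: 2 guaiacol
Product: 3 4-bromo-2-methoxyphenol
Conditions: NBS (1.0 equiv), MeCN, 0 °C → rt
Reagents that add atoms: N-bromosuccinimide, O=C1CCC(=O)N1Br
Why: In this electrophilic aromatic bromination the free OH is the dominant director, so NBS in MeCN brominates para to OH.

Step 3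
Reactants: 3 4-bromo-2-methoxyphenol; 4 potassium vinyltrifluoroborate
Product: 5 4-vinylguaiacol (4-ethenyl-2-methoxyphenol)
Conditions: PdCl2(dppf)·CH2Cl2 (3 mol%), Cs2CO3, THF/H2O 9:1, 80 °C, trace BHT
Reagents that add atoms: none
Why: Suzuki–Miyaura vinylation tolerates the free phenol, and running it before silylation keeps the fluoride released from the trifluoroborate away from any silyl ether.

Step 4
Reactants: 5 4-vinylguaiacol
Product: 6 tert-butyl(4-ethenyl-2-methoxyphenoxy)dimethylsilane
Conditions: TBSCl, imidazole, CH2Cl2, rt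
Reagents that add atoms: tert-butyldimethylsilyl chloride, CC(C)(C)[Si](C)(C)Cl
Why: Standard phenol silylation removes the H-atom-donating ArO–H before the radical step.

Step 5
Reactants: 7 4-iodophenol; 8 (2S,3S)-1,2:3,4-diepoxybutane
Product: 11 4-{(2S)-2-hydroxy-2-[(2S)-oxiran-2-yl]ethyl}phenol, via chloromagnesium 4-iodophenolate 9 (not isolated), via chloromagnesium 4-(chloromagnesio)phenolate 10 (not isolated)
Conditions: MeMgCl (1.0 equiv), LiCl, THF, −30 °C; i-PrMgCl (1.1 equiv), −30 → 25 °C; CuI (10 mol%), 8 (3 equiv), −40 → 0 °C; then H2O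
Reagents that add atoms: none
Why: Deprotonation and LiCl-assisted I/Mg exchange give an aryl Grignard reagent that opens one terminal CH2 of the C2-symmetric diepoxide by Cu-catalysed SN2 attack; excess 8 favours mono-opening, and neither C–O bond at C5 or C6 is touched, so both (S) centres come intact from 8.

Step 6
Reactants: 11 4-{(2S)-2-hydroxy-2-[(2S)-oxiran-2-yl]ethyl}phenol
Product: 12 tert-butyl{4-[(2S)-2-(tert-butyldimethylsilyloxy)-2-[(2S)-oxiran-2-yl]ethyl]phenoxy}dimethylsilane
Conditions: TBSCl (2.5 equiv), imidazole, DMF, rt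
Reagents that add atoms: tert-butyldimethylsilyl chloride, CC(C)(C)[Si](C)(C)Cl
Why: Double silylation caps the phenol and the C6-OH in one operation, which blocks γ-lactone, hemiketal and furan formation in step 7 and leaves the epoxide untouched.

Step 7 (key step)
Reactants: 12 bis-TBS epoxide; 6 tert-butyl(4-ethenyl-2-methoxyphenoxy)dimethylsilane (1.3 equiv); 13 carbon monoxide
Product: 16 (2R,6S)-2-[4-(tert-butyldimethylsilyloxy)-3-methoxyphenyl]-6-{(1S)-1-(tert-butyldimethylsilyloxy)-2-[4-(tert-butyldimethylsilyloxy)phenyl]ethyl}oxan-4-one, via (2R,3S)-3-(tert-butyldimethylsilyloxy)-4-[4-(tert-butyldimethylsilyloxy)phenyl]-1-iodobutan-2-ol 14 (not isolated), via (1E,5S,6S)-6-(tert-butyldimethylsilyloxy)-1-[4-(tert-butyldimethylsilyloxy)-3-methoxyphenyl]-5-hydroxy-7-[4-(tert-butyldimethylsilyloxy)phenyl]hept-1-en-3-one 15 (not isolated)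
Conditions: CO (45 atm), Pd(PPh3)4 (5 mol%), 2,6-lutidine·HI (30 mol%), PhH/MeCN 4:1, hν (Xe lamp, Pyrex), 25 °C; vent; Amberlyst-15, CH2Cl2, rt
Reagents that add atoms: none
Why: Proposed new method: lutidinium iodide opens the epoxide of 12 at the terminal C4 to iodohydrin 14, photoexcited Pd(0) abstracts iodine to give a primary β-hydroxyalkyl radical with no fast intramolecular outlet, this is carbonylated under pressure to the C3 acyl radical, which adds to the CH2 terminus of styrene 6, and the benzylic radical is captured by Pd(I)–I and loses β-H to give (E)-enone 15; the HI released is carried by lutidine to the next epoxide, so no stoichiometric base (which would only re-close 14) is needed and every atom of the three partners ends in the product; acid then drives the reversible 6-endo-trig oxa-Michael addition of C5-OH to the diequatorial 2,6-cis ring, setting C1 (R) under thermodynamic control from the fixed C5 centre; closest known reaction types are the Pd/light carbonylative Mizoroki–Heck reaction of alkyl iodides with styrenes, in-situ iodohydrin formation in reductive epoxide cross-couplings, and the acid-resin cyclisation of β-hydroxy enones to cis-2,6-tetrahydropyran-4-ones.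

Step 8
Reactants: 16 2,6-cis-oxan-4-one
Product: 18 rhoiptelol B, via (2R,4S,6S)-2-[4-(tert-butyldimethylsilyloxy)-3-methoxyphenyl]-6-{(1S)-1-(tert-butyldimethylsilyloxy)-2-[4-(tert-butyldimethylsilyloxy)phenyl]ethyl}oxan-4-ol 17 (not isolated)
Conditions: L-Selectride (1.3 equiv), THF, −78 °C; then TBAF (5 equiv), −78 °C → rt; H2O
Reagents that add atoms: none
Why: In this diastereoselective ketone reduction the bulky tri-sec-butylborohydride attacks the diequatorial chair along the equatorial trajectory to give the axial (4S) alcohol, trans to both ring substituents, and fluoride then cleaves the three silyl ethers without touching a stereocentre.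

## Compound list
1 | catechol | Oc1ccccc1O | starting material
2 | guaiacol | COc1ccccc1O | intermediate
3 | 4-bromo-2-methoxyphenol | COc1cc(Br)ccc1O | intermediate
4 | potassium vinyltrifluoroborate | C=C[B-](F)(F)F.[K+] | starting material
5 | 4-vinylguaiacol | COc1cc(C=C)ccc1O | intermediate
6 | tert-butyl(4-ethenyl-2-methoxyphenoxy)dimethylsilane | COc1cc(C=C)ccc1O[Si](C)(C)C(C)(C)C | intermediate
7 | 4-iodophenol | Oc1ccc(I)cc1 | starting material
8 | (2S,3S)-1,2:3,4-diepoxybutane | C1O[C@@H]1[C@@H]1CO1 | starting material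
9 | chloromagnesium 4-iodophenolate | Cl[Mg]Oc1ccc(I)cc1 | intermediate
10 | chloromagnesium 4-(chloromagnesio)phenolate | Cl[Mg]Oc1ccc([Mg]Cl)cc1 | intermediate
11 | 4-{(2S)-2-hydroxy-2-[(2S)-oxiran-2-yl]ethyl}phenol | Oc1ccc(C[C@H](O)[C@@H]2CO2)cc1 | intermediate
12 | bis-TBS ether of 11 | CC(C)(C)[Si](C)(C)Oc1ccc(C[C@H](O[Si](C)(C)C(C)(C)C)[C@@H]2CO2)cc1 | intermediate
13 | carbon monoxide | [C-]#[O+] | starting material
14 | (2R,3S)-iodohydrin | CC(C)(C)[Si](C)(C)Oc1ccc(C[C@H](O[Si](C)(C)C(C)(C)C)[C@@H](O)CI)cc1 | intermediate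
15 | (1E,5S,6S)-β-hydroxy enone | COc1cc(/C=C/C(=O)C[C@H](O)[C@@H](O[Si](C)(C)C(C)(C)C)Cc2ccc(O[Si](C)(C)C(C)(C)C)cc2)ccc1O[Si](C)(C)C(C)(C)C | intermediate
16 | (2R,6S)-2,6-cis-oxan-4-one, side chain (1S) | COc1cc([C@H]2CC(=O)C[C@@H]([C@@H](O[Si](C)(C)C(C)(C)C)Cc3ccc(O[Si](C)(C)C(C)(C)C)cc3)O2)ccc1O[Si](C)(C)C(C)(C)C | intermediate
17 | tris-TBS rhoiptelol B, (2R,4S,6S), side chain (1S) | COc1cc([C@H]2C[C@H](O)C[C@@H]([C@@H](O[Si](C)(C)C(C)(C)C)Cc3ccc(O[Si](C)(C)C(C)(C)C)cc3)O2)ccc1O[Si](C)(C)C(C)(C)C | intermediate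
18 | rhoiptelol B | COc1cc([C@H]2C[C@H](O)C[C@@H]([C@@H](O)Cc3ccc(O)cc3)O2)ccc1O | target

## Step count and risks
Total steps: 8. Longest linear sequence: 6 (steps 1, 2, 3, 4, 7, 8).

**Most likely to fail: step 7.**
- The iodide shuttle may be slow.
- The β-hydroxyalkyl or acyl species may be lost at palladium through β-OH elimination or β-lactone formation.
- The electron-rich styrene may oligomerise.

The fallback separates the three events. It sets out from 12. LiI/AcOH (THF, rt) gives iodohydrin 14 as an isolated compound. TESCl/imidazole caps the C5 hydroxyl to give (2R,3S)-3-(tert-butyldimethylsilyloxy)-4-[4-(tert-butyldimethylsilyloxy)phenyl]-1-iodo-2-(triethylsilyloxy)butane F1. This plain primary iodide goes through the established stoichiometric-base carbonylative radical Heck reaction with 6 (CO 45 atm, Pd(PPh3)4, DBU, PhH/H2O, hν). The product is (1E,5S,6S)-6-(tert-butyldimethylsilyloxy)-1-[4-(tert-butyldimethylsilyloxy)-3-methoxyphenyl]-7-[4-(tert-butyldimethylsilyloxy)phenyl]-5-(triethylsilyloxy)hept-1-en-3-one F2. CSA in MeOH/CH2Cl2 at 0 °C removes only the TES group, and the liberated 15 closes on Amberlyst-15. The fallback comes back to the route at 16.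

**Second: step 5.**
- The very electron-rich dimagnesiated phenolate may exchange sluggishly.
- It may be poorly soluble.
- It may open 8 twice.

The fallback gives up the unprotected nucleophile. It sets out from 7. TBSCl/imidazole gives tert-butyl(4-iodophenoxy)dimethylsilane F3. i-PrMgCl·LiCl (THF, −20 °C) converts it into 4-(tert-butyldimethylsilyloxy)phenylmagnesium chloride F4. CuI-catalysed opening of excess 8 then gives (1S)-2-[4-(tert-butyldimethylsilyloxy)phenyl]-1-[(2S)-oxiran-2-yl]ethan-1-ol F5. Silylation of the secondary alcohol (TBSCl, imidazole, DMF) comes back to the route at 12, at the cost of one extra step.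

**Third: step 8.**
- Axial selectivity may be too low.
- The borane residues may complicate the telescoped desilylation.

The fallback reaches the axial alcohol by inversion instead of by reagent control. It sets out from 16. NaBH4 (MeOH/CH2Cl2, −20 °C) gives the equatorial alcohol (2R,4R,6S)-2-[4-(tert-butyldimethylsilyloxy)-3-methoxyphenyl]-6-{(1S)-1-(tert-butyldimethylsilyloxy)-2-[4-(tert-butyldimethylsilyloxy)phenyl]ethyl}oxan-4-ol F6. Mitsunobu reaction (4-nitrobenzoic acid, PPh3, DIAD, toluene) inverts C4 to give the (2R,4S,6S)-4-nitrobenzoate of tris-TBS rhoiptelol B F7. K2CO3/MeOH followed by TBAF in the same flask removes the ester and all silyl groups. The fallback comes back to the route at 18.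

## Further compounds
F1 | step 7 | (2R,3S)-3-(tert-butyldimethylsilyloxy)-4-[4-(tert-butyldimethylsilyloxy)phenyl]-1-iodo-2-(triethylsilyloxy)butane | CC(C)(C)[Si](C)(C)Oc1ccc(C[C@H](O[Si](C)(C)C(C)(C)C)[C@@H](O[Si](CC)(CC)CC)CI)cc1
F2 | step 7 | (1E,5S,6S)-5-O-TES enone | COc1cc(/C=C/C(=O)C[C@H](O[Si](CC)(CC)CC)[C@@H](O[Si](C)(C)C(C)(C)C)Cc2ccc(O[Si](C)(C)C(C)(C)C)cc2)ccc1O[Si](C)(C)C(C)(C)C
F3 | step 5 | tert-butyl(4-iodophenoxy)dimethylsilane | CC(C)(C)[Si](C)(C)Oc1ccc(I)cc1
F4 | step 5 | 4-(tert-butyldimethylsilyloxy)phenylmagnesium chloride | CC(C)(C)[Si](C)(C)Oc1ccc([Mg]Cl)cc1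
F5 | step 5 | (1S)-2-[4-(tert-butyldimethylsilyloxy)phenyl]-1-[(2S)-oxiran-2-yl]ethan-1-ol | CC(C)(C)[Si](C)(C)Oc1ccc(C[C@H](O)[C@@H]2CO2)cc1
F6 | step 8 | (2R,4R,6S)-equatorial alcohol, tris-TBS | COc1cc([C@H]2C[C@@H](O)C[C@@H]([C@@H](O[Si](C)(C)C(C)(C)C)Cc3ccc(O[Si](C)(C)C(C)(C)C)cc3)O2)ccc1O[Si](C)(C)C(C)(C)C
F7 | step 8 | (2R,4S,6S)-4-nitrobenzoate, tris-TBS | COc1cc([C@H]2C[C@H](OC(=O)c4ccc(cc4)[N+](=O)[O-])C[C@@H]([C@@H](O[Si](C)(C)C(C)(C)C)Cc3ccc(O[Si](C)(C)C(C)(C)C)cc3)O2)ccc1O[Si](C)(C)C(C)(C)C
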